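# Hansforester A: synthesis design around a biomimetic pentaketide fold for ring B

## The problem

Hansforester A (30) has almost no carbon framework beyond three benzene rings: an orsellinate (ring A), a 2,4-dihydroxy-6-(2-oxypropyl)benzoate (ring B) and a 5-(2-oxypropyl)resorcinol (ring C) are joined head to tail by four ester bonds through two (R)-3-hydroxybutanoate spacers. Two of these esters are benzoates with both ortho positions occupied (OH and CH3 on ring A, OH and CH2 on ring B) and bound to secondary carbinols, the worst case for acylation with an activated benzoic acid. The four stereocentres are all (R) carbinol carbons at least four atoms apart, so none can direct another; each must come from a chiral building block, and each ester must be formed at the acyl carbon so that the carbinol configuration is retained. Each 3-(aroyloxy)butanoate is a β-acyloxy ester that eliminates to a crotonate under strong base, and a free 2-hydroxypropyl group next to the ring B ester can lactonise to a 3,4-dihydroisocoumarin and expel everything to its right. Six phenols and four esters rule out hydrolytic or strongly basic deprotection at the end. The enabling feature is the pattern of ring B, with carboxyl at C1, oxygen at C2 and C4 and carbon at C6: this is a pentaketide chain folded by an aldol bond between chain C2 and chain C7, and ring carbon C6 with its three side-chain carbons is an (R)-3-hydroxybutanoate unit. Ring A shows the same pattern with a methyl group (a tetraketide), so both hindered benzoates can exist as ordinary β-keto esters of an open chain before their rings are closed.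

## Retrosynthesis

**30 ⇒ 29.** The four O–CH2Ph bonds on rings B and C are cut first. Benzyl is preferred over acetal, silyl or acyl protection because hydrogenolysis is the one global deprotection that touches neither the four esters nor the β-acyloxy motifs. Ring A needs no protection because it is made last. The forward step only requires that the ester oxygens, which sit on homobenzylic carbons, stay intact.

**29 ⇒ 27 ⇒ 25 + 23.** In ring A the bond between the ester-bearing carbon and the methyl-bearing carbon is cut (C2–C7 of a 3,5,7-trioxooctanoate), giving open-chain triketo ester 27 via cyclic aldol 28. The ester C–O bond of 27 is then cut at the acyl carbon, giving alcohol 23 and acylketene 26, which arises from diketo-dioxinone 25 by loss of acetone. The neighbouring cut, at the aliphatic ester next to the ring B side chain, would need a pre-formed ring A aroyloxybutanoic acid. That acid would need benzyl groups on its phenols, an orthogonal carboxyl ester, and activation of a β-aroyloxy acyl donor prone to elimination, costing about two more steps. The chosen cut removes ring A and its hindered ester in two operations, and 25 is one step from 12 by terminal acetylation of the mixed sodium lithium dianion 24. That dianion is raised with NaH and then n-BuLi, so that no secondary amine is present beside the small, reactive acetyl donor. The forward reaction asks for ketene capture by the secondary hydroxyl of 23 under neutral thermolysis, then a fold of the kind already rehearsed at ring B.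

**23 ⇒ 21 + 3.** The ester between the left butanoate carbonyl and the side-chain oxygen of ring B is cut. The acyl partner is silyl-protected acid 3, a β-silyloxy acid that can be activated without elimination and that is used three times in the route. The forward esterification must be faster than lactonisation of the side-chain hydroxyl of 21 onto the ring B ester; fluoride then frees the hydroxyl of 23.

**21 ⇒ 20 ⇒ 19.** Only protecting groups change: the silyl ether returns to the side chain and the benzyl ethers leave the ring B phenols. The phenols must be capped before the side-chain hydroxyl is freed, otherwise the 4-OH would compete in the esterification. The silyl ether in turn keeps the side-chain oxygen from lactonising during benzylation. The forward benzylation must not trigger elimination in the right half.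

**19 ⇒ 17.** This is the strategic cut: the ring B bond between the ester-bearing carbon and the side-chain-bearing carbon (C2–C7 of a decanoate) is opened and both phenols return to ketones, via cyclic aldol 18. Cutting the benzoate C–O bond or the aryl–CH2 bond instead would leave a di-ortho-substituted benzoic acid to be joined to the β-hydroxy ester 9. That alcohol can be neither deprotonated nor subjected to inversion chemistry. Precursor 17 has no ring and its ester is an unhindered β-keto ester. The forward step must favour aldol closure over Claisen closure and pyranone formation and must leave the silyloxy group at C9 in place.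

**17 ⇒ 15 + 9.** The ester C–O bond at C1 is cut: 17 is the adduct of alcohol 9 and acylketene 16, the retro-[4+2] fragment of diketo-dioxinone 15. A free triketo acid would self-condense on activation, whereas the dioxinone keeps C1–C3 masked until thermolysis and needs no coupling agent or base. The forward step asks that the hydroxyl of 9 captures 16 faster than 16 cyclises on itself.

**15 ⇒ 12 + 3, and 12 ⇒ 10.** The C6–C7 bond of the chain is cut to the terminal carbanion of dilithium dianion 14 (from keto-dioxinone 12) and imidazolide 13 (from acid 3). Carbons C7–C10 therefore carry the side-chain stereocentre in from the chiral pool. A second cut at C4–C5 takes 12 back to commercial dioxinone 10, through dienolate 11 and a two-carbon acyl donor. The forward acylation must occur at the terminal carbon of 14 without β-elimination of the silyloxy group.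

**9 ⇒ 7 + 3, 7 ⇒ 4 + 5, 3 ⇒ 1.** The aliphatic ester of the right half is cut to alcohol 7 and acid 3. The aryl–CH2 bond of 7 is cut to Grignard reagent 6 (from bromide 4) and epoxide 5. Acid 3 is the silyl ether of hydroxy acid 1, formed through bis-silyl compound 2. All four stereocentres thus come from two commercial compounds, 1 and 5, and the forward steps only have to avoid touching them: epoxide opening at CH2 and esterification at the acyl carbon.

## Roads not taken

**Alternative 1:** The two bonds from ester oxygen to the arylpropyl carbinol carbons are cut, leading to diketone A2, in which each butanoyl carbonyl is bonded directly to an (R)-configured α-methyl carbon. A peracid would insert oxygen on the more substituted side of both ketones with retention (double Baeyer–Villiger oxidation) to give hexa-acetate A1.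
- Merits: two C–O bonds and two stereocentres are delivered in one operation. The 2-oxypropyl benzoate never exists as a free alcohol, so the lactonisation that threatens compound 21 cannot occur, and the silyl on/off steps disappear. In these respects it is better than the chosen plan.
- Weak points: each ketone of A2 is a β-aroyloxy ketone and is more prone to elimination than the β-acyloxy esters of the target. Its α-stereocentre is enolisable, so the configuration is at risk before migration. The arenes are electron-rich and face a peracid. The six aryl acetates of A1 must then be solvolysed beside four other esters. A2 also still contains both hindered benzoates, so the hardest bonds are not addressed.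
- Comparison: the chosen plan sets against it carbinol stereocentres that are never next to a carbonyl, deprotection by hydrogenolysis, and hindered benzoates that come from the ring-forming step itself.

**Alternative 2:** The aryl–CH2 bond of ring B and the adjacent ester C–O bond are cut. Divalent palladium (Pd(OAc)2 with an amino acid ligand) would palladate the only free ortho C–H of benzoic acid A4 under carboxylate direction. The aryl–palladium would open epoxide 5 at CH2, and the alkoxide would close lactone A3.
- Merits: ring B with its side chain and stereocentre comes in one catalytic step from two simple inputs. The intermediates are robust arenes, not labile polycarbonyl chains. In step count to the ring B core and in ease of handling it is clearly better than the chosen plan.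
- Weak points: A3 is exactly the dihydroisocoumarin that the target must not form. To go on, the lactone must be opened and the hydroxy acid protected before it relactonises. The di-ortho-substituted acid must then be joined to the base-sensitive secondary alcohol 9, for which neither alkoxide acylation nor inversion chemistry is available.
- Comparison: the chosen plan needs more steps to reach ring B. Against that, its ester to 9 exists before the ring does, and the same fold also provides ring A.

**Alternative 3:** The C1–C2 bond of the right-hand butanoate and its ester C–O bond are cut. Tetracarbonylcobaltate (NaCo(CO)4, or Co2(CO)8 with a pyridine promoter) would open epoxide 5 at CH2 and carbon monoxide would insert. Alcohol 7 would cleave the acylcobalt to give hydroxy ester A5, which is identical with compound 9.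
- Merits: it is one step from 7 where the chosen plan needs two, it is fully atom-economical, it uses no protecting group, and both right-half stereocentres come from the same epoxide. For this one bond it is better.
- Weak points: the reaction is reliable when the alcohol is the solvent. With 7 as the limiting partner, β-lactone formation, oligoester formation through the product hydroxyl, and epoxide isomerisation all compete, and pressurised carbon monoxide is needed. It also solves only the easiest of the four esters and is silent on rings A and B.
- Comparison: the chosen plan needs acid 3 for two other bonds anyway, so the saving would be a single step. The carbonylation could be grafted onto the route later.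

Key step: step 8

Remark on the chemistry: the polycarbonyl compounds 15, 17, 25 and 27 exist as keto–enol mixtures and are drawn as the all-keto tautomers; 17 and 27 are carried forward crude after evaporation of toluene.

## Route

Step 1
Reactants: 1 (R)-3-hydroxybutanoic acid
Product: 3 (R)-3-[(tert-butyldimethylsilyl)oxy]butanoic acid, via bis-silyl ester 2 (not isolated)
Conditions: TBSCl (2.2 equiv), imidazole (4.5 equiv), DMF, rt; then K2CO3, MeOH/THF/H2O, rt; 1 M HCl to pH 4, 0 °C
Reagents that add atoms: tert-butyldimethylsilyl chloride (TBSCl), CC(C)(C)[Si](C)(C)Cl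
Why: Silylation of hydroxyl and carboxyl followed by selective solvolysis of the much more labile silyl ester; the stereocentre of 1 is not involved.

Step 2
Reactants: 4 1,3-bis(benzyloxy)-5-bromobenzene; 5 (R)-propylene oxide
Product: 7 (R)-1-[3,5-bis(benzyloxy)phenyl]propan-2-ol, via aryl Grignard reagent 6 (not isolated)
Conditions: Mg, I2 (cat.), THF, reflux; then cuprous iodide CuI (10 mol %), 5 (1.5 equiv), −30 → 0 °C; aq. NH4Cl work-up
Reagents that add atoms: none
Why: Copper-catalysed Grignard opening of a terminal epoxide by SN2 attack at the unsubstituted CH2; the C–O bond at the stereocentre is untouched, so the (R) configuration of 5 appears unchanged in 7.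

Step 3
Reactants: 7 (R)-1-[3,5-bis(benzyloxy)phenyl]propan-2-ol; 3 (R)-3-[(tert-butyldimethylsilyl)oxy]butanoic acid
Product: 8 (R)-1-[3,5-bis(benzyloxy)phenyl]propan-2-yl (R)-3-[(tert-butyldimethylsilyl)oxy]butanoate
Conditions: DCC (1.2 equiv), DMAP (0.1 equiv), CH2Cl2, 0 °C → rt
Reagents that add atoms: none
Why: Steglich esterification; the bond forms at the acyl carbon so the carbinol of 7 is retained, and the β-silyloxy acid has no good leaving group for elimination.

Step 4
Reactants: 8 silyl ether of the right half
Product: 9 (R)-1-[3,5-bis(benzyloxy)phenyl]propan-2-yl (R)-3-hydroxybutanoate (right-half alcohol)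
Conditions: HF·pyridine, pyridine, THF, 0 °C → rt
Reagents that add atoms: none
Why: Fluoride desilylation in a buffered acidic medium, which avoids the retro-aldol and elimination pathways that a basic fluoride source could open in a β-hydroxy ester.

Step 5
Reactants: 10 2,2,6-trimethyl-4H-1,3-dioxin-4-one
Product: 12 2,2-dimethyl-6-(2-oxopropyl)-4H-1,3-dioxin-4-one, via lithium dienolate 11 (not isolated)
Conditions: 10 (2 equiv), LiN(SiMe3)2 (2 equiv), THF, −78 °C; AcCl (1 equiv), −78 → −20 °C; aq. NH4Cl
Reagents that add atoms: acetyl chloride, CC(=O)Cl
Why: Vinylogous Claisen acylation: γ-deprotonation gives the dienolate, which is C-acylated at the γ-carbon; the second equivalent of dienolate absorbs the more acidic proton of 12 and is recovered as 10.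

Step 6
Reactants: 12 2,2-dimethyl-6-(2-oxopropyl)-4H-1,3-dioxin-4-one; 3 (R)-3-[(tert-butyldimethylsilyl)oxy]butanoic acid
Product: 15 6-[(R)-6-(tert-butyldimethylsilyloxy)-2,4-dioxoheptyl]-2,2-dimethyl-4H-1,3-dioxin-4-one (diketo-dioxinone B), via acyl imidazolide 13 (not isolated), via dilithium dianion 14 (not isolated)
Conditions: 3, CDI (1.1 equiv), THF, rt; separately 12, LiN(iPr)2 (2.2 equiv), THF, −78 °C; add the imidazolide solution, −78 → −40 °C; aq. NH4Cl
Reagents that add atoms: none
Why: Claisen-type C-acylation of a 1,3-dicarbonyl dianion, which reacts at its terminal, last-formed and most nucleophilic carbon; the departing imidazolide deprotonates the new β-diketone and so prevents over-acylation, and the silyloxy group is too poor a leaving group for E1cB loss.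

Step 7
Reactants: 15 diketo-dioxinone B (1.2 equiv); 9 right-half alcohol
Product: 17 triketo ester: (R)-9-(tert-butyldimethylsilyloxy)-3,5,7-trioxodecanoate of alcohol 9, via acylketene 16 (not isolated)
Conditions: toluene, 110 °C, N2 sweep to remove acetone; evaporate, use crude
Reagents that add atoms: none
Why: Retro-hetero-Diels–Alder fragmentation of the dioxinone releases acetone and an acylketene, which the secondary hydroxyl of 9 captures by nucleophilic addition; no coupling agent or base is present, so the β-hydroxy ester and all stereocentres are untouched.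

Step 8
Reactants: 17 triketo ester
Product: 19 ring B resorcylate: 2,4-dihydroxy-6-[(R)-2-(tert-butyldimethylsilyloxy)propyl]benzoate of alcohol 9, via cyclic aldol 18 (not isolated)
Conditions: Et3N (3 equiv), CH2Cl2, rt; then AcOH, rt; aqueous wash
Reagents that add atoms: none
Why: Triethylamine enolises the tetracarbonyl array of 17; the C2 carbanion, doubly activated by the ester and the C3 ketone, adds to the C7 ketone to give cyclic aldol 18, which loses water by E1cB and tautomerises at C3 and C5 to arene 19, aromatisation making the sequence irreversible. The closest known reaction type is the biomimetic aldol aromatisation of 3,5,7-triketo esters to 6-alkyl-2,4-dihydroxybenzoates, the laboratory counterpart of the orsellinate fold. Ring B closes in a 6-(enolexo)-exo-trig mode by formation of the C2–C7 bond. No stereocentre is created: the two sp3 centres of 18 are erased on aromatisation, and the three existing (R) carbinols are not enolisable and are left alone. The step needs aldol closure to beat Claisen closure (C6 onto the ester carbonyl) and O-acylation to a 4-hydroxy-2-pyranone; both competitors must expel a secondary alkoxide from an ester, which a tertiary amine at room temperature does not promote, whereas the aldol path needs no leaving group. Among the enolates, C2 is the only doubly activated methylene that can reach a ketone through a six-membered transition state; the singly activated C8, which could attack C3, is far less acidic. The silyloxy group at C9 is a poor leaving group, so elimination across C8–C9 is not expected, and the weak base spares the β-acyloxy ester of the right half.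

Step 9
Reactants: 19 ring B resorcylate
Product: 20 2,4-bis(benzyloxy)-6-[(R)-2-(tert-butyldimethylsilyloxy)propyl]benzoate of alcohol 9
Conditions: BnBr (3 equiv), K2CO3 (3 equiv), n-Bu4NI (cat.), DMF, rt → 40 °C
Reagents that add atoms: benzyl bromide, BrCc1ccccc1
Why: Williamson etherification of the para phenol and then the hydrogen-bonded ortho phenol; carbonate is too weak to deprotonate the ester α-CH2 to a useful extent, and the silyl ether blocks the side-chain oxygen.

Step 10
Reactants: 20 bis-benzyl ether
Product: 21 2,4-bis(benzyloxy)-6-[(R)-2-hydroxypropyl]benzoate of alcohol 9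
Conditions: HF·pyridine, pyridine, THF, 0 °C; used at once
Reagents that add atoms: none
Why: Fluoride desilylation under buffered acidic conditions; the benzoate carbonyl is now flanked by OBn and CH2 and twisted out of the ring plane, which slows attack by the liberated hydroxyl.

Step 11
Reactants: 21 side-chain alcohol; 3 (R)-3-[(tert-butyldimethylsilyl)oxy]butanoic acid
Product: 22 2,4-bis(benzyloxy)-6-[(R)-2-{[(R)-3-(tert-butyldimethylsilyloxy)butanoyl]oxy}propyl]benzoate of alcohol 9
Conditions: 3 (1.5 equiv), DCC (1.5 equiv), DMAP (0.1 equiv), CH2Cl2, 0 °C → rt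
Reagents that add atoms: none
Why: Steglich esterification with no stoichiometric amine base, so intermolecular acyl transfer to the secondary hydroxyl should outrun lactonisation; the carbinol configuration is retained.

Step 12
Reactants: 22 silyl ether
Product: 23 2,4-bis(benzyloxy)-6-[(R)-2-{[(R)-3-hydroxybutanoyl]oxy}propyl]benzoate of alcohol 9
Conditions: HF·pyridine, pyridine, THF, 0 °C → rt
Reagents that add atoms: none
Why: Same buffered fluoride desilylation as in step 4; both β-aroyloxy esters are stable to these non-basic conditions.

Step 13
Reactants: 12 2,2-dimethyl-6-(2-oxopropyl)-4H-1,3-dioxin-4-one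
Product: 25 6-(2,4-dioxopentyl)-2,2-dimethyl-4H-1,3-dioxin-4-one (diketo-dioxinone A), via sodium lithium dianion 24 (not isolated)
Conditions: NaH (1.1 equiv), THF, 0 °C; n-BuLi (1.05 equiv), −78 → −20 °C; N-acetylimidazole (1.0 equiv), −78 → −40 °C; aq. NH4Cl
Reagents that add atoms: N-acetylimidazole, CC(=O)n1ccnc1
Why: Huckin–Weiler generation of a 1,3-dicarbonyl dianion: hydride removes the acidic CH2 proton and butyllithium then removes a CH3 proton of the enolate, whose lactone carbonyl is deactivated by conjugation. Claisen-type C-acylation then occurs at the terminal, most nucleophilic carbon, as in step 6, and no secondary amine is present to consume the acetyl donor.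

Step 14
Reactants: 25 diketo-dioxinone A (1.5 equiv); 23 hydroxy ester
Product: 27 3,5,7-trioxooctanoate of alcohol 23, via acylketene 26 (not isolated)
Conditions: toluene, 110 °C, N2 sweep; evaporate, use crude
Reagents that add atoms: none
Why: Retro-hetero-Diels–Alder generation of the acylketene and its capture by the secondary hydroxyl of 23, the same alcohol type as 9 in step 7; the neutral conditions leave the two β-aroyloxy esters intact.

Step 15
Reactants: 27 triketo ester
Product: 29 tetra-O-benzyl hansforester A: 2,4-dihydroxy-6-methylbenzoate of alcohol 23, via cyclic aldol 28 (not isolated)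
Conditions: Et3N (3 equiv), CH2Cl2, rt; then AcOH, rt; aqueous wash
Reagents that add atoms: none
Why: The aldol aromatisation of step 8 repeated on the tetraketide chain: the C2 carbanion adds to the C7 methyl ketone (6-exo-trig), then dehydration and enolisation give the orsellinate; no stereocentre is formed, and Claisen and pyranone closure are again disfavoured by the poor secondary alkoxide leaving group.

Step 16
Reactants: 29 tetra-O-benzyl hansforester A
Product: 30 hansforester A
Conditions: H2 (1 atm), 10 % Pd/C, EtOAc, rt
Reagents that add atoms: none
Why: Catalytic hydrogenolysis of four aryl benzyl ethers under neutral conditions; the ester oxygens sit on homobenzylic carbons and are not cleaved, and no base or acid is present to disturb the β-acyloxy esters.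

## Compound list

1 | (R)-3-hydroxybutanoic acid | C[C@@H](O)CC(=O)O | starting material
2 | tert-butyldimethylsilyl (R)-3-[(tert-butyldimethylsilyl)oxy]butanoate | C[C@@H](O[Si](C)(C)C(C)(C)C)CC(=O)O[Si](C)(C)C(C)(C)C | intermediate
3 | (R)-3-[(tert-butyldimethylsilyl)oxy]butanoic acid | C[C@@H](O[Si](C)(C)C(C)(C)C)CC(=O)O | intermediate
4 | 1,3-bis(benzyloxy)-5-bromobenzene | Brc1cc(OCc2ccccc2)cc(OCc2ccccc2)c1 | starting material
5 | (R)-propylene oxide | C[C@@H]1CO1 | starting material
6 | [3,5-bis(benzyloxy)phenyl]magnesium bromide | Br[Mg]c1cc(OCc2ccccc2)cc(OCc2ccccc2)c1 | intermediate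
7 | (R)-1-[3,5-bis(benzyloxy)phenyl]propan-2-ol | C[C@@H](O)Cc1cc(OCc2ccccc2)cc(OCc2ccccc2)c1 | intermediate
8 | (R)-1-[3,5-bis(benzyloxy)phenyl]propan-2-yl (R)-3-[(tert-butyldimethylsilyl)oxy]butanoate | C[C@@H](O[Si](C)(C)C(C)(C)C)CC(=O)O[C@H](C)Cc1cc(OCc2ccccc2)cc(OCc2ccccc2)c1 | intermediate
9 | (R)-1-[3,5-bis(benzyloxy)phenyl]propan-2-yl (R)-3-hydroxybutanoate (right-half alcohol) | C[C@@H](O)CC(=O)O[C@H](C)Cc1cc(OCc2ccccc2)cc(OCc2ccccc2)c1 | intermediate
10 | 2,2,6-trimethyl-4H-1,3-dioxin-4-one | CC1=CC(=O)OC(C)(C)O1 | starting material
11 | lithium dienolate of 10 (lithium 2,2-dimethyl-6-methylidene-6H-1,3-dioxin-4-olate) | [Li+].C=C1C=C([O-])OC(C)(C)O1 | intermediate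
12 | 2,2-dimethyl-6-(2-oxopropyl)-4H-1,3-dioxin-4-one | CC(=O)CC1=CC(=O)OC(C)(C)O1 | intermediate
13 | (R)-3-[(tert-butyldimethylsilyl)oxy]-1-(1H-imidazol-1-yl)butan-1-one | C[C@@H](O[Si](C)(C)C(C)(C)C)CC(=O)n1ccnc1 | intermediate
14 | dilithium dianion of 12 (bis-enolate from loss of one CH2 and one CH3 proton) | [Li+].[Li+].C=C([O-])C=C1C=C([O-])OC(C)(C)O1 | intermediate
15 | 6-[(R)-6-(tert-butyldimethylsilyloxy)-2,4-dioxoheptyl]-2,2-dimethyl-4H-1,3-dioxin-4-one | C[C@@H](O[Si](C)(C)C(C)(C)C)CC(=O)CC(=O)CC1=CC(=O)OC(C)(C)O1 | intermediate
16 | (R)-9-(tert-butyldimethylsilyloxy)-3,5,7-trioxodec-1-en-1-one (acylketene) | C[C@@H](O[Si](C)(C)C(C)(C)C)CC(=O)CC(=O)CC(=O)C=C=O | intermediate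
17 | (R)-9-(tert-butyldimethylsilyloxy)-3,5,7-trioxodecanoate of alcohol 9 | C[C@@H](O[Si](C)(C)C(C)(C)C)CC(=O)CC(=O)CC(=O)CC(=O)O[C@H](C)CC(=O)O[C@H](C)Cc1cc(OCc2ccccc2)cc(OCc2ccccc2)c1 | intermediate
18 | 2-hydroxy-4,6-dioxo-2-[(R)-2-(tert-butyldimethylsilyloxy)propyl]cyclohexane-1-carboxylate of alcohol 9 (ring carbons C1 and C2 unassigned) | C[C@@H](O[Si](C)(C)C(C)(C)C)CC1(O)CC(=O)CC(=O)C1C(=O)O[C@H](C)CC(=O)O[C@H](C)Cc1cc(OCc2ccccc2)cc(OCc2ccccc2)c1 | intermediate
19 | 2,4-dihydroxy-6-[(R)-2-(tert-butyldimethylsilyloxy)propyl]benzoate of alcohol 9 | C[C@@H](O[Si](C)(C)C(C)(C)C)Cc1cc(O)cc(O)c1C(=O)O[C@H](C)CC(=O)O[C@H](C)Cc1cc(OCc2ccccc2)cc(OCc2ccccc2)c1 | intermediate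
20 | 2,4-bis(benzyloxy)-6-[(R)-2-(tert-butyldimethylsilyloxy)propyl]benzoate of alcohol 9 | C[C@@H](O[Si](C)(C)C(C)(C)C)Cc1cc(OCc2ccccc2)cc(OCc2ccccc2)c1C(=O)O[C@H](C)CC(=O)O[C@H](C)Cc1cc(OCc2ccccc2)cc(OCc2ccccc2)c1 | intermediate
21 | 2,4-bis(benzyloxy)-6-[(R)-2-hydroxypropyl]benzoate of alcohol 9 | C[C@@H](O)Cc1cc(OCc2ccccc2)cc(OCc2ccccc2)c1C(=O)O[C@H](C)CC(=O)O[C@H](C)Cc1cc(OCc2ccccc2)cc(OCc2ccccc2)c1 | intermediate
22 | 2,4-bis(benzyloxy)-6-[(R)-2-{[(R)-3-(tert-butyldimethylsilyloxy)butanoyl]oxy}propyl]benzoate of alcohol 9 | C[C@@H](O[Si](C)(C)C(C)(C)C)CC(=O)O[C@H](C)Cc1cc(OCc2ccccc2)cc(OCc2ccccc2)c1C(=O)O[C@H](C)CC(=O)O[C@H](C)Cc1cc(OCc2ccccc2)cc(OCc2ccccc2)c1 | intermediate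
23 | 2,4-bis(benzyloxy)-6-[(R)-2-{[(R)-3-hydroxybutanoyl]oxy}propyl]benzoate of alcohol 9 | C[C@@H](O)CC(=O)O[C@H](C)Cc1cc(OCc2ccccc2)cc(OCc2ccccc2)c1C(=O)O[C@H](C)CC(=O)O[C@H](C)Cc1cc(OCc2ccccc2)cc(OCc2ccccc2)c1 | intermediate
24 | sodium lithium dianion of 12 (bis-enolate from loss of one CH2 and one CH3 proton) | [Na+].[Li+].C=C([O-])C=C1C=C([O-])OC(C)(C)O1 | intermediate
25 | 6-(2,4-dioxopentyl)-2,2-dimethyl-4H-1,3-dioxin-4-one | CC(=O)CC(=O)CC1=CC(=O)OC(C)(C)O1 | intermediate
26 | 3,5,7-trioxooct-1-en-1-one (acylketene) | CC(=O)CC(=O)CC(=O)C=C=O | intermediate
27 | 3,5,7-trioxooctanoate of alcohol 23 | CC(=O)CC(=O)CC(=O)CC(=O)O[C@H](C)CC(=O)O[C@H](C)Cc1cc(OCc2ccccc2)cc(OCc2ccccc2)c1C(=O)O[C@H](C)CC(=O)O[C@H](C)Cc1cc(OCc2ccccc2)cc(OCc2ccccc2)c1 | intermediate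
28 | 2-hydroxy-2-methyl-4,6-dioxocyclohexane-1-carboxylate of alcohol 23 (ring carbons C1 and C2 unassigned) | CC1(O)CC(=O)CC(=O)C1C(=O)O[C@H](C)CC(=O)O[C@H](C)Cc1cc(OCc2ccccc2)cc(OCc2ccccc2)c1C(=O)O[C@H](C)CC(=O)O[C@H](C)Cc1cc(OCc2ccccc2)cc(OCc2ccccc2)c1 | intermediate
29 | tetra-O-benzyl hansforester A (2,4-dihydroxy-6-methylbenzoate of alcohol 23; rings B and C benzylated) | Cc1cc(O)cc(O)c1C(=O)O[C@H](C)CC(=O)O[C@H](C)Cc1cc(OCc2ccccc2)cc(OCc2ccccc2)c1C(=O)O[C@H](C)CC(=O)O[C@H](C)Cc1cc(OCc2ccccc2)cc(OCc2ccccc2)c1 | intermediate
30 | hansforester A | Cc1cc(O)cc(O)c1C(=O)O[C@H](C)CC(=O)O[C@H](C)Cc1cc(O)cc(O)c1C(=O)O[C@H](C)CC(=O)O[C@H](C)Cc1cc(O)cc(O)c1 | target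

## Step count and risk assessment

Total: 16 steps. Longest linear sequence: 12 steps (1, 3, 4, 7, 8, 9, 10, 11, 12, 14, 15, 16).

**Step 8 (key step; the same applies to step 15).**
- Risk: the open chain may cyclise in the wrong sense, either by O-acylation to a pyranone or by Claisen closure, each with loss of the alcohol portion. The dehydration of the aldol may also stall, so that acid treatment strong enough to finish it also removes the silyl group.
- Fallback: ring closure and ester formation are exchanged. Diketo-dioxinone 15 is aromatised on its own with Et3N in CH2Cl2; its carboxyl is locked in the heterocycle and cannot leave. This gives (R)-5-[2-(tert-butyldimethylsilyloxy)propyl]-7-hydroxy-2,2-dimethyl-4H-1,3-benzodioxin-4-one F1. Irradiation of F1 near 300 nm in CH2Cl2 with alcohol 9 expels acetone and generates an ortho-quinone ketene, which 9 traps. The route is rejoined at 19.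

**Step 6.**
- Risk: proton transfer from the α-CH2 of the imidazolide to the strongly basic dianion may outrun acylation. O-acylation or acylation at the internal carbon may also intrude.
- Fallback: starting from 10, dienolate 11 is acylated with allyl malonyl chloride to give allyl 4-(2,2-dimethyl-4-oxo-4H-1,3-dioxin-6-yl)-3-oxobutanoate F2. Acid 3 is converted with 1-chloro-N,N,2-trimethylprop-1-en-1-amine into (R)-3-[(tert-butyldimethylsilyl)oxy]butanoyl chloride F3. Soft enolisation of F2 with MgCl2 and pyridine and C-acylation by F3 gives the tricarbonyl allyl ester F4. Zerovalent palladium (Pd(PPh3)4) with morpholine removes the allyl group, and decarboxylation returns to the route at 15 without any strong base.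

**Step 7.**
- Risk: capture of the acylketene by the hindered, precious alcohol 9, used near stoichiometry, may be slower than intramolecular cyclisation of the ketene to a pyranone.
- Fallback: the ketene is trapped with a cheap alcohol in excess and ring C is attached afterwards.
  - Acid 1 is alkylated with allyl bromide and Cs2CO3 in DMF to give allyl (R)-3-hydroxybutanoate F5.
  - Thermolysis of 15 with excess F5 gives the allyl triketo ester F6.
  - The Et3N fold gives the allyl ester resorcylate F7.
  - Benzylation gives the bis-benzyl ether F8.
  - Pd(PPh3)4 with morpholine gives the acid F9.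
  - Steglich esterification of F9 with alcohol 7 at 0 °C rejoins the route at 20.

**Step 9.**
- Risk: base-induced E1cB loss of the ring B carboxylate from the β-aroyloxy ester during the slow alkylation of the hydrogen-bonded ortho phenol.
- Fallback: starting from 19, both phenols are etherified under neutral redox-condensation conditions (Mitsunobu reaction with benzyl alcohol, PPh3 and diisopropyl azodicarboxylate in THF). This arrives at 20 with no carbonate base and no new compound.

**Step 11 (with step 10).**
- Risk: lactonisation of the side-chain hydroxyl of 21 onto the ring B ester, with expulsion of the right half, promoted by the nucleophilic catalyst before acylation is complete.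
- Fallback: starting from 21, the hydroxyl is acylated under neutral thermal conditions by heating with dioxinone 10 in toluene (acetylketene capture) to give the acetoacetate F10. Noyori asymmetric hydrogenation of F10 with RuCl2[(R)-BINAP] then sets the (R)-carbinol under catalyst control. The route is rejoined at 23, bypassing 22.

**Step 13.**
- Risk: nucleophilic addition of butyllithium to the lactone carbonyl of the sodium enolate may compete with the second deprotonation, and proton transfer from the acetyl donor to the dianion may outrun acylation.
- Fallback: ring A is brought in preformed, without activation of its acid. Commercial 2,4-dihydroxy-6-methylbenzoic acid is condensed with acetone in trifluoroacetic acid and trifluoroacetic anhydride to give 7-hydroxy-2,2,5-trimethyl-4H-1,3-benzodioxin-4-one F11. Starting from 23, irradiation near 300 nm in CH2Cl2 with an excess of F11 expels acetone and generates an ortho-quinone ketene, which the hydroxyl of 23 traps. The route is rejoined at 29, and steps 13 to 15 are bypassed.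

## Further compounds

F1 | step 8 | (R)-5-[2-(tert-butyldimethylsilyloxy)propyl]-7-hydroxy-2,2-dimethyl-4H-1,3-benzodioxin-4-one | C[C@@H](O[Si](C)(C)C(C)(C)C)Cc1cc(O)cc2OC(C)(C)OC(=O)c12
F2 | step 6 | allyl 4-(2,2-dimethyl-4-oxo-4H-1,3-dioxin-6-yl)-3-oxobutanoate | C=CCOC(=O)CC(=O)CC1=CC(=O)OC(C)(C)O1
F3 | step 6 | (R)-3-[(tert-butyldimethylsilyl)oxy]butanoyl chloride | C[C@@H](O[Si](C)(C)C(C)(C)C)CC(=O)Cl
F4 | step 6 | allyl 2-[(R)-3-(tert-butyldimethylsilyloxy)butanoyl]-4-(2,2-dimethyl-4-oxo-4H-1,3-dioxin-6-yl)-3-oxobutanoate | C=CCOC(=O)C(C(=O)C[C@@H](C)O[Si](C)(C)C(C)(C)C)C(=O)CC1=CC(=O)OC(C)(C)O1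
F5 | step 7 | allyl (R)-3-hydroxybutanoate | C[C@@H](O)CC(=O)OCC=C
F6 | step 7 | (R)-4-(allyloxy)-4-oxobutan-2-yl (R)-9-(tert-butyldimethylsilyloxy)-3,5,7-trioxodecanoate | C[C@@H](O[Si](C)(C)C(C)(C)C)CC(=O)CC(=O)CC(=O)CC(=O)O[C@H](C)CC(=O)OCC=C
F7 | step 7 | (R)-4-(allyloxy)-4-oxobutan-2-yl 2,4-dihydroxy-6-[(R)-2-(tert-butyldimethylsilyloxy)propyl]benzoate | C[C@@H](O[Si](C)(C)C(C)(C)C)Cc1cc(O)cc(O)c1C(=O)O[C@H](C)CC(=O)OCC=C
F8 | step 7 | (R)-4-(allyloxy)-4-oxobutan-2-yl 2,4-bis(benzyloxy)-6-[(R)-2-(tert-butyldimethylsilyloxy)propyl]benzoate | C[C@@H](O[Si](C)(C)C(C)(C)C)Cc1cc(OCc2ccccc2)cc(OCc2ccccc2)c1C(=O)O[C@H](C)CC(=O)OCC=C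
F9 | step 7 | (R)-3-({2,4-bis(benzyloxy)-6-[(R)-2-(tert-butyldimethylsilyloxy)propyl]benzoyl}oxy)butanoic acid | C[C@@H](O[Si](C)(C)C(C)(C)C)Cc1cc(OCc2ccccc2)cc(OCc2ccccc2)c1C(=O)O[C@H](C)CC(=O)O
F0 | step 9 | none | none
F10 | step 11 | 2,4-bis(benzyloxy)-6-[(R)-2-(3-oxobutanoyloxy)propyl]benzoate of alcohol 9 | CC(=O)CC(=O)O[C@H](C)Cc1cc(OCc2ccccc2)cc(OCc2ccccc2)c1C(=O)O[C@H](C)CC(=O)O[C@H](C)Cc1cc(OCc2ccccc2)cc(OCc2ccccc2)c1
F11 | step 13 | 7-hydroxy-2,2,5-trimethyl-4H-1,3-benzodioxin-4-one | Cc1cc(O)cc2OC(C)(C)OC(=O)c12
A1 | alternative 1 | hexa-O-acetyl hansforester A | Cc1cc(OC(C)=O)cc(OC(C)=O)c1C(=O)O[C@H](C)CC(=O)O[C@H](C)Cc1cc(OC(C)=O)cc(OC(C)=O)c1C(=O)O[C@H](C)CC(=O)O[C@H](C)Cc1cc(OC(C)=O)cc(OC(C)=O)c1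
A2 | alternative 1 | hexa-acetate diketone (A1 without the two ester oxygens on the arylpropyl carbons; each butanoyl carbonyl bonded to an (R)-α-methyl carbon) | Cc1cc(OC(C)=O)cc(OC(C)=O)c1C(=O)O[C@H](C)CC(=O)[C@H](C)Cc1cc(OC(C)=O)cc(OC(C)=O)c1C(=O)O[C@H](C)CC(=O)[C@H](C)Cc1cc(OC(C)=O)cc(OC(C)=O)c1
A3 | alternative 2 | (R)-6,8-bis(benzyloxy)-3-methyl-3,4-dihydroisocoumarin | C[C@@H]1Cc2cc(OCc3ccccc3)cc(OCc3ccccc3)c2C(=O)O1
A4 | alternative 2 | 2,4-bis(benzyloxy)benzoic acid | OC(=O)c1ccc(OCc2ccccc2)cc1OCc1ccccc1
A5 | alternative 3 | (R)-1-[3,5-bis(benzyloxy)phenyl]propan-2-yl (R)-3-hydroxybutanoate (identical with 9) | C[C@@H](O)CC(=O)O[C@H](C)Cc1cc(OCc2ccccc2)cc(OCc2ccccc2)c1
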